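## Structural features

The target (34) is a germacranolide: a ten-membered carbocycle C1–C10 fused across C6–C7 to an α-methylene-γ-butyrolactone (O6–C12(=O)–C11(=C13)–C7). The fusion is trans (H6 and H7 on opposite faces), and C6, C7 and C8 are contiguous stereocentres (6R,7R,8R). Along the C5–C9 chain O6 is syn and O8 is anti to the C11 branch; a fourth, remote centre is the (S)-α-carbon of the 2-methylbutanoate on O8. Both ring olefins are trisubstituted and cis within the ring: C1=C10 carries the C14 formyl group (an enal) and C4=C5 carries the C15 hydroxymethyl group (both are E by CIP only because C14 and C15 outrank the ring carbons). Fragile elements are the two Michael acceptors (enal and α-methylene lactone), the secondary ester next to O6 (acyl migration, and the competing 8,12-lactone if O8 were free), the epimerisable α-carbon of the ester, and the cyclodeca-1,5-diene, which is open to transannular reactions in acid. The real difficulty is to close a ten-membered ring that holds two geometrically defined trisubstituted olefins while the 1,2,3-triad and four differentiated oxygen functions stay in order. The key step exploits that C10 is the α-carbon of the enal, that C9 must be cis to C2 across C1=C10, and that C10 is homoallylic to the C8 carbinol. C14–C10≡C1 is therefore a propynal acetal, C2 an organocopper carbon and C8–C9 a terminal epoxide, so that syn-carbometalation followed by retentive epoxide opening writes the olefin geometry directly.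

## Logic of the disconnections

34 ⇒ 33. Only the O15–Si bond is cut. C15 stays masked to the end because the C12 primary allylic alcohol must be oxidised while C15 is present. The demand is a fluoride source mild enough for an enal, an α-methylene lactone and a secondary ester.

33 ⇒ 32. The C4=C5 ring bond is cut, which opens the ten-membered ring to a C6 vinyl group and a C4 methylidene group. This is the only ring bond whose two ends can be carried as unreactive terminal olefins through all earlier steps. In 32 the other two olefins are conjugated to carbonyl groups and should not compete for the carbene, and the trans lactone and the cis C1=C10 bond pre-organise the chain. The forward metathesis must work at high dilution and must give the ring-cis trisubstituted olefin.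

32 ⇒ 29. The O6–C12 acyl bond is cut and C12 is taken back to the alcohol level. The α-methylene lactone, which no organocopper step would tolerate, becomes a 2-methylidene-1,4-diol. The forward oxidation must select the primary allylic alcohol over the secondary one and must find O6 as the only free hydroxyl able to close a five-membered lactol.

29 ⇒ 28 ⇒ 26 + 27. The two O–Si bonds at O6 and O12 and the acetal at C14 are restored, then the O8–acyl bond is cut. The ester goes on while O6 is still silylated, so O8 and O6 are never free together. The forward acylation must not epimerise the α-carbon of 27, and the acid unmasking must spare the C15 silyl ether and the ester.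

26 ⇒ 6 + 22 + 21. The C1–C2 and C9–C10 bonds are cut. They flank the C1=C10 olefin: C10 becomes the copper-bearing carbon of a syn-carbometalated alkyne, C2 an organocopper carbon, and C9 the free end of an epoxide whose other carbon is already the C8 carbinol. A fifteen-carbon triene with three stereocentres falls into a four-carbon iodide, a three-carbon alkyne and a seven-carbon epoxide that alone carries the stereocentres. The forward step must place copper at C10, keep the alkenylcopper configurationally intact and cold enough not to lose ethoxide, and open the epoxide at C9 only.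

6 ⇒ 5 ⇒ 2 + 3, and 2 ⇒ 1. The C2–I bond is traced to C2–OH, and the C3–C4 bond is cut between an alkenyl anion at C4 and the two-carbon epoxide 3. The two oxygens of 5 come from different reagents and are differentiated from the start. The demand is a clean bromine–lithium exchange on 2 without silyl migration.

21 ⇒ 20 ⇒ 18 ⇒ 17. The O6–Si bond, then the C9–O bond of the epoxide, then the PMB ether at O9 are undone. O6 is silylated last, so that the free O6 hydroxyl can direct the earlier C–C bond formation. The demand is selective activation of the primary C9 hydroxyl of the triol 18 and three-membered closure from O8 faster than five-membered closure from O6.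

17 ⇒ 13 + 16 (16 from 14 through 15; 14 ⇒ 1). The C7–C11 bond is cut: C11 becomes an alkenylmagnesium carbon and C7 an epoxide carbon. One SN2 event with inversion sets C7 relative to both neighbours and releases O8. The demand is attack at C7 and not at C8; this is expected from the free alkoxide at C6 and from the ether oxygen on C9, which deactivates C8.

13 ⇒ 12. The C7–O and C8–O bonds of the epoxide are removed to give the E-olefin of a racemic secondary divinyl-type carbinol. A reagent-controlled epoxidation run as a kinetic resolution sets C6, C7 and C8 at once. The price is that at most half of 12 is used.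

12 ⇒ 11 ⇒ 8 + 9, and 8 ⇒ 7. The E-olefin is traced to the alkyne, and the C6–C7 bond is cut between an acetylide and the aldehyde carbon of 9. All carbons come from three-carbon feedstocks. The demands are 1,2-addition to the enal and a trans-selective reduction that does not expel the C9 alkoxide.

## Other disconnections considered

Alternative 1: The cut is the C1=C10 double bond, traced to the eleven-membered cyclic sulfone A1 in which sulfur links C1 and C10 and C10 also carries the C14 methyl ester. In the forward sense a Ramberg–Bäcklund reaction with in-situ halogenation (CBr2F2, KOH on alumina) would brominate the doubly activated C10, the C1 carbanion would close the episulfone, and loss of SO2 would give the cyclodecadiene ester A2.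
- In its favour: the large ring is closed by C–S bond formation, which is easier than any C–C macrocyclisation and on this point better than the metathesis of 32. The C4=C5 geometry is fixed in an open chain before ring closure, again better than in the chosen plan. The site of halogenation is unambiguous.
- Against it here: nothing in A1 dictates the geometry of the extrusion, and a trisubstituted enoate in a ten-membered ring can form ring-cis or ring-trans. The chosen plan sets the same geometry by a stereospecific syn addition. Closure at a tertiary, ester-bearing bromide is hindered, and hot hydroxide on alumina endangers the methyl ester.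
- Step economy: A2 still needs ester-to-aldehyde redox adjustment, acetonide removal, lactonisation, PMB removal, acylation and desilylation, roughly seven steps against five after 26. On the triad the two plans are equal, since A1 would need the same C6–C8 chemistry as 21.

Alternative 2: The cut is C7–C8 with transposition of the olefin; the precursor is the open-chain aldehyde A3, a C6-substituted butenolide with a tributylstannylmethyl group on C11 and the C8 aldehyde at the end of the diene chain. In the forward sense BF3·OEt2 would activate the aldehyde, C7 would attack it in an SE2′ sense, the double bond would move to C11=C13, and the ten-membered ring of A4 would close.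
- In its favour: one step forms the ring, the C7–C8 bond, two stereocentres and the α-methylene lactone. Both olefin geometries are fixed before ring closure, which is better than the chosen plan. A4 is about four steps from the target, equal to or slightly better than the five after 26.
- Against it here: a ten-membered ring is closed by a carbonyl addition with no conformational help, so oligomerisation and protodestannylation compete. The trans lactone requires the tethered aldehyde to reach the butenolide face opposite to its own point of attachment at C6. The C8 configuration depends on the macrocyclic transition state and on nothing in A3. The chosen plan sets C6, C7 and C8 early by reagent and substrate control.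
- Step economy: A3 is a long linear chain with two acyclically defined trisubstituted olefins, a sensitive allylstannane and an enantioenriched butenolide, so the overall count is not lower.

Alternative 3: The cut is C8–C9, paired with re-formation of a C1–C6 bond, which contracts the ten-membered ring to the perillyl-derived cyclohexenol A5 (a cis-1,6-dialkenylcyclohex-2-en-1-ol). In the forward sense the potassium alkoxide of A5 (KH) would undergo an anionic oxy-Cope [3,3] shift that cleaves C1–C6, forms C8–C9 and gives the cyclodecadienone A6.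
- In its favour: ring expansion avoids macrocyclisation entropy altogether and is the most reliable ring-forming event of the four plans. The C4=C5 ring-cis geometry is inherited from the six-membered ring, better than the metathesis of 32. C8 can be set by transfer from the enol ether geometry, and the starting ring is chiral-pool material.
- Against it here: a ring-cis C1=C10 bond needs the chair in which the C1–C2 ring bond is axial, which is not the usual preference, so this geometry is less secure than in the chosen plan. The enolate formed has the PMB-oxy group in the β-position and can eliminate it. A6 lacks C11–C13 and both the C6 and C7 stereocentres, which would have to be installed on a flexible ten-membered ketone with little control.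
- Step economy: the post-key-step sequence (C7 alkylation, C6 reduction, lactonisation, C14 oxidation, protecting-group changes, acylation) is clearly longer than the five steps after 26.

Key step: step 13

Remark: atoms keep the germacrane numbers of the target throughout; TBS = tert-butyldimethylsilyl, TBDPS = tert-butyldiphenylsilyl, PMB = 4-methoxybenzyl; 1, 3 (as a THF solution), 7, 9, 22 and 27 are taken as commercial.

Step 1
Reactants: 1 2-bromoprop-2-en-1-ol
Product: 2 [(2-bromoprop-2-en-1-yl)oxy](tert-butyl)diphenylsilane
Conditions: TBDPSCl, imidazole, CH2Cl2, 0 °C → rt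
Reagents that add atoms: tert-butyl(chloro)diphenylsilane, CC(C)(C)[Si](Cl)(c1ccccc1)c1ccccc1
Why: Standard silyl ether formation on a primary allylic alcohol; the TBDPS group is chosen to survive the later aqueous acid that removes the TBS groups.

Step 2
Reactants: 2 [(2-bromoprop-2-en-1-yl)oxy](tert-butyl)diphenylsilane; 3 oxirane
Product: 5 3-{[(tert-butyldiphenylsilyl)oxy]methyl}but-3-en-1-ol, via alkenyllithium 4 (not isolated)
Conditions: t-BuLi (2 equiv), Et2O, −78 °C; then 3 (THF solution), BF3·OEt2, −78 °C
Reagents that add atoms: none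
Why: Bromine–lithium exchange gives the 2-lithioallyl ether, which opens BF3-activated oxirane by SN2 attack at CH2. C2 and C3 are thereby attached to C4 with the two oxygens already differentiated, so no statistical protection of a diol is needed.

Step 3
Reactants: 5 3-{[(tert-butyldiphenylsilyl)oxy]methyl}but-3-en-1-ol
Product: 6 tert-butyl[(4-iodo-2-methylidenebutyl)oxy]diphenylsilane
Conditions: I2, PPh3, imidazole, CH2Cl2, 0 °C → rt
Reagents that add atoms: iodine, II
Why: Appel-type iodination of a primary alcohol through the alkoxyphosphonium iodide; the silyl ether and the 1,1-disubstituted olefin are inert.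

Step 4
Reactants: 7 prop-2-yn-1-ol
Product: 8 1-methoxy-4-[(prop-2-yn-1-yloxy)methyl]benzene
Conditions: NaH, PMBCl, Bu4NI (cat.), THF, 0 °C → rt
Reagents that add atoms: 4-methoxybenzyl chloride, COc1ccc(CCl)cc1
Why: Williamson ether synthesis; the PMB group later serves as the ether oxygen on C9 that steers the epoxide opening and is removable by oxidation in the presence of silyl ethers.

Step 5
Reactants: 8 1-methoxy-4-[(prop-2-yn-1-yloxy)methyl]benzene; 9 prop-2-enal
Product: 11 rac-6-[(4-methoxyphenyl)methoxy]hex-1-en-4-yn-3-ol, via lithium acetylide 10 (not isolated)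
Conditions: n-BuLi, THF, −78 °C; then 9, −78 °C; aq. NH4Cl
Reagents that add atoms: none
Why: A lithium acetylide adds 1,2 to the enal at low temperature and forms the C6–C7 bond; the racemic carbinol is resolved in step 7.

Step 6
Reactants: 11 rac-6-[(4-methoxyphenyl)methoxy]hex-1-en-4-yn-3-ol
Product: 12 rac-(4E)-6-[(4-methoxyphenyl)methoxy]hexa-1,4-dien-3-ol
Conditions: NaAlH2(OCH2CH2OMe)2, THF, 0 °C; aq. potassium sodium tartrate
Reagents that add atoms: none
Why: Alkoxide-directed trans-hydroalumination of a propargylic alcohol and protonolysis give the E-allylic alcohol; the isolated vinyl group is untouched. The temperature is kept at 0 °C so that the alkenylalane does not expel the C9 alkoxide to an allene.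

Step 7
Reactants: 12 rac-(4E)-6-[(4-methoxyphenyl)methoxy]hexa-1,4-dien-3-ol
Product: 13 (1R)-1-[(2R,3R)-3-{[(4-methoxyphenyl)methoxy]methyl}oxiran-2-yl]prop-2-en-1-ol
Conditions: Ti(OiPr)4 (0.15 equiv), D-(−)-diisopropyl tartrate (0.2 equiv), t-BuOOH (0.45 equiv), 4 Å MS, CH2Cl2, −20 °C
Reagents that add atoms: tert-butyl hydroperoxide, CC(C)(C)OO
Why: Sharpless asymmetric epoxidation run as a kinetic resolution. With the D-(−)-tartrate the (R)-carbinol should react much faster, at its E-disubstituted olefin and anti to the hydroxyl (erythro), which fixes C6 and sets C7 and C8 in one reagent-controlled event. The (S)-carbinol and the monosubstituted vinyl group are left and the (S)-carbinol is separated.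

Step 8
Reactants: 1 2-bromoprop-2-en-1-ol
Product: 14 [(2-bromoprop-2-en-1-yl)oxy](tert-butyl)dimethylsilane
Conditions: TBSCl, imidazole, CH2Cl2, 0 °C → rt
Reagents that add atoms: tert-butyl(chloro)dimethylsilane, CC(C)(C)[Si](C)(C)Cl
Why: Standard silylation; the TBS ether on O12 is later removed together with the one on O6.

Step 9
Reactants: 14 [(2-bromoprop-2-en-1-yl)oxy](tert-butyl)dimethylsilane; 13 (1R)-1-[(2R,3R)-3-{[(4-methoxyphenyl)methoxy]methyl}oxiran-2-yl]prop-2-en-1-ol
Product: 17 (2S,3S,4R)-3-[3-(TBS-oxy)prop-1-en-2-yl]-1-(PMB-oxy)hex-5-ene-2,4-diol, via alkenyllithium 15 (not isolated), via alkenylmagnesium bromide 16 (not isolated)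
Conditions: 14 (3.5 equiv), t-BuLi (7 equiv), Et2O, −78 °C; MgBr2·OEt2, −78 → −40 °C; CuI (0.3 equiv), then 13, THF/Et2O, −40 → −10 °C
Reagents that add atoms: none
Why: Copper-catalysed SN2 opening of a 2,3-epoxy alcohol by an alkenyl Grignard reagent forms C7–C11 with inversion at C7, which places C11 syn to O6 and anti to O8. Attack at C7 is expected because the magnesium alkoxide on C6 guides the reagent to the neighbouring carbon and the ether oxygen on C9 deactivates C8. One equivalent of 16 is spent on the hydroxyl.

Step 10
Reactants: 17 (2S,3S,4R)-3-[3-(TBS-oxy)prop-1-en-2-yl]-1-(PMB-oxy)hex-5-ene-2,4-diol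
Product: 18 (2S,3S,4R)-3-[3-(TBS-oxy)prop-1-en-2-yl]hex-5-ene-1,2,4-triol
Conditions: DDQ (1.3 equiv), CH2Cl2/pH 7 buffer (10:1), 0 °C
Reagents that add atoms: none
Why: Oxidative cleavage of the PMB ether through the benzylic oxocarbenium ion, which water intercepts; the silyl ether, the olefins and the unactivated secondary alcohols are not oxidised under these buffered conditions.

Step 11
Reactants: 18 (2S,3S,4R)-3-[3-(TBS-oxy)prop-1-en-2-yl]hex-5-ene-1,2,4-triol
Product: 20 (3R,4S)-4-[(2S)-oxiran-2-yl]-5-[(TBS-oxy)methyl]hexa-1,5-dien-3-ol, via primary tosylate 19 (not isolated)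
Conditions: TsCl (1.05 equiv), Et3N, Bu2SnO (5 mol %), CH2Cl2, 0 °C; then K2CO3, MeOH, 0 °C
Reagents that add atoms: none
Why: Stannylene-catalysed sulfonylation selects the primary hydroxyl of the 1,2-diol, and the vicinal alkoxide then closes the epoxide (3-exo-tet, intramolecular Williamson reaction). This closure is expected to be much faster than five-membered ether formation from O6. The C8–O bond is not touched, so C8 keeps its configuration.

Step 12
Reactants: 20 (3R,4S)-4-[(2S)-oxiran-2-yl]-5-[(TBS-oxy)methyl]hexa-1,5-dien-3-ol
Product: 21 (3R,4R)-3-(TBS-oxy)-4-[(2S)-oxiran-2-yl]-5-[(TBS-oxy)methyl]hexa-1,5-diene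
Conditions: TBSOTf, 2,6-lutidine, CH2Cl2, −78 °C
Reagents that add atoms: tert-butyldimethylsilyl trifluoromethanesulfonate, CC(C)(C)[Si](C)(C)OS(=O)(=O)C(F)(F)F
Why: Silylation of the hindered secondary allylic alcohol with the silyl triflate at low temperature, where the terminal epoxide is not opened; the descriptor at C7 changes from S to R only through CIP priorities.

Step 13
Reactants: 6 tert-butyl[(4-iodo-2-methylidenebutyl)oxy]diphenylsilane; 22 3,3-diethoxyprop-1-yne; 21 (3R,4R)-3-(TBS-oxy)-4-[(2S)-oxiran-2-yl]-5-[(TBS-oxy)methyl]hexa-1,5-diene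
Product: 26 (3R,4R,5R,7E)-7-(diethoxymethyl)-3-(TBS-oxy)-4-[3-(TBS-oxy)prop-1-en-2-yl]-11-[(TBDPS-oxy)methyl]dodeca-1,7,11-trien-5-ol, via alkyllithium 23 (not isolated), via alkylcopper 24 (not isolated), via alkenylcopper 25 (not isolated)
Conditions: 6 (1.6 equiv), t-BuLi (3.2 equiv), Et2O/pentane, −78 °C; CuBr·SMe2 (1.6 equiv), Et2O/SMe2, −45 °C; 22 (1.5 equiv), −45 → −30 °C; then 21 (1.0 equiv), BF3·OEt2 (1.5 equiv), −78 °C; aq. NH4Cl/NH3
Reagents that add atoms: none
Why: Proposed new method: the alkylcopper 24 (monovalent copper) should add syn across the triple bond of 22, with the alkyl group on the terminal carbon C1 and copper on C10, where an acetal oxygen holds it, and the configurationally stable alkenylcopper 25 should then open the BF3-activated epoxide 21 at its unsubstituted carbon C9 with retention at C10; the closest known reaction types are the syn-carbocupration of propargylic acetals followed by alkylation of the alkenylcopper, and the BF3-assisted opening of terminal epoxides by alkenylcopper reagents, here joined in one flask. Two skeletal bonds (C1–C2 and C9–C10) are formed and no ring is closed. No stereocentre is created: C6, C7 and C8 come from 21, and C8 keeps its spatial arrangement because only C9 is attacked (its descriptor changes from S to R through CIP priorities alone). The stereochemical issue is the olefin: syn addition puts C2 and copper cis, and retentive substitution therefore puts C2 cis to C9 and trans to the acetal carbon C14, as the enal of the target requires. Regiochemistry of the carbometalation is secured by the terminal alkyne and by oxygen coordination of copper, and regiochemistry of the epoxide opening by the difference between the CH2 carbon C9 and the branched C8. Chemoselectivity requires that the alkenylcopper is kept at or below −30 °C in ether without THF, and at −78 °C once BF3 is present, so that anti β-elimination of ethoxide to an ethoxyallene does not overtake the opening. The silyl ethers and the three unactivated olefins are inert to the organocopper reagent.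

Step 14
Reactants: 26 (3R,4R,5R,7E)-7-(diethoxymethyl)-3-(TBS-oxy)-4-[3-(TBS-oxy)prop-1-en-2-yl]-11-[(TBDPS-oxy)methyl]dodeca-1,7,11-trien-5-ol; 27 (2S)-2-methylbutanoic acid
Product: 28 (3R,4R,5R,7E)-7-(diethoxymethyl)-3-(TBS-oxy)-4-[3-(TBS-oxy)prop-1-en-2-yl]-11-[(TBDPS-oxy)methyl]dodeca-1,7,11-trien-5-yl (2S)-2-methylbutanoate
Conditions: 27 (1.5 equiv), DCC, DMAP (cat.), CH2Cl2, 0 °C → rt
Reagents that add atoms: none
Why: Steglich esterification of the only free hydroxyl (O8); run cold with catalytic DMAP, the α-branched acid should not epimerise. Acylating before O6 is freed rules out any confusion of O6 and O8 later.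

Step 15
Reactants: 28 (3R,4R,5R,7E)-7-(diethoxymethyl)-3-(TBS-oxy)-4-[3-(TBS-oxy)prop-1-en-2-yl]-11-[(TBDPS-oxy)methyl]dodeca-1,7,11-trien-5-yl (2S)-2-methylbutanoate
Product: 29 (3R,4S,5R,7E)-7-formyl-3-hydroxy-4-(3-hydroxyprop-1-en-2-yl)-11-[(TBDPS-oxy)methyl]dodeca-1,7,11-trien-5-yl (2S)-2-methylbutanoate
Conditions: 1 M aq. HCl/THF (1:4), rt
Reagents that add atoms: water, O
Why: Acid hydrolysis cleaves both TBS ethers and the allylic diethyl acetal in one operation, while the far more acid-stable primary TBDPS ether and the ester should remain. The open-chain triene has no transannular pathway, which is why the acid step precedes ring closure.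

Step 16
Reactants: 29 (3R,4S,5R,7E)-7-formyl-3-hydroxy-4-(3-hydroxyprop-1-en-2-yl)-11-[(TBDPS-oxy)methyl]dodeca-1,7,11-trien-5-yl (2S)-2-methylbutanoate
Product: 32 (1R,3E)-1-[(2R,3R)-2-ethenyl-4-methylidene-5-oxooxolan-3-yl]-3-formyl-7-[(TBDPS-oxy)methyl]octa-3,7-dien-1-yl (2S)-2-methylbutanoate, via C12 aldehyde 30 (not isolated), via lactol 31 (not isolated)
Conditions: TEMPO (0.2 equiv), PhI(OAc)2 (2.5 equiv), CH2Cl2, rt
Reagents that add atoms: none
Why: TEMPO/PhI(OAc)2 oxidative lactonisation: the primary allylic C12 alcohol is oxidised much faster than the secondary C6 alcohol, O6 traps the aldehyde as the five-membered lactol (5-exo-trig), and the lactol is oxidised on to the lactone. C6 and C7 are untouched, so the trans relation of the lactone is that of the triad, and the acylated O8 excludes the 8,12-lactone.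

Step 17
Reactants: 32 (1R,3E)-1-[(2R,3R)-2-ethenyl-4-methylidene-5-oxooxolan-3-yl]-3-formyl-7-[(TBDPS-oxy)methyl]octa-3,7-dien-1-yl (2S)-2-methylbutanoate
Product: 33 15-O-TBDPS ether of the target: (6R,7R,8R)-8-[(2S)-2-methylbutanoyloxy]-14-oxo-15-(TBDPS-oxy)germacra-1(10),4,11(13)-trien-12,6-olide with both ring olefins cis in the ring
Conditions: second-generation Grubbs catalyst (10 mol %), toluene (1 mM), 80 °C
Reagents that add atoms: none
Why: Ring-closing olefin metathesis between the C6 vinyl group and the C4 methylidene group closes the ten-membered ring with loss of ethene. The enal and the α-methylene lactone are electron-poor conjugated olefins that should not engage the carbene, so the six-membered closure onto C10 that an unconjugated C1=C10 bond might allow is suppressed. The ring-cis geometry at C4=C5 is expected for a ten-membered ring that already holds a cis olefin and a trans-fused lactone, but it is not enforced.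

Step 18
Reactants: 33 15-O-TBDPS ether of the target
Product: 34 (6R,7R,8R)-15-hydroxy-8-[(2S)-2-methylbutanoyloxy]-14-oxogermacra-1(10),4,11(13)-trien-12,6-olide with both ring olefins cis in the ring (CNP0168859.6)
Conditions: HF·pyridine, pyridine, THF, 0 °C → rt
Reagents that add atoms: none
Why: Fluoride-mediated cleavage of the primary silyl ether under buffered, weakly acidic conditions that an enal, an α-methylene lactone and a secondary ester tolerate; no basic alkoxide is generated that could add to the acceptors or move the acyl group.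

## Compound list

1 | 2-bromoprop-2-en-1-ol | C=C(Br)CO | starting material
2 | [(2-bromoprop-2-en-1-yl)oxy](tert-butyl)diphenylsilane | C=C(Br)CO[Si](c1ccccc1)(c1ccccc1)C(C)(C)C | intermediate
3 | oxirane | C1CO1 | starting material
4 | [3-(TBDPS-oxy)prop-1-en-2-yl]lithium | [Li]C(=C)CO[Si](c1ccccc1)(c1ccccc1)C(C)(C)C | intermediate
5 | 3-{[(tert-butyldiphenylsilyl)oxy]methyl}but-3-en-1-ol | C=C(CCO)CO[Si](c1ccccc1)(c1ccccc1)C(C)(C)C | intermediate
6 | tert-butyl[(4-iodo-2-methylidenebutyl)oxy]diphenylsilane | C=C(CO[Si](c1ccccc1)(c1ccccc1)C(C)(C)C)CCI | intermediate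
7 | prop-2-yn-1-ol | C#CCO | starting material
8 | 1-methoxy-4-[(prop-2-yn-1-yloxy)methyl]benzene | C#CCOCc1ccc(OC)cc1 | intermediate
9 | prop-2-enal | C=CC=O | starting material
10 | {3-[(4-methoxyphenyl)methoxy]prop-1-yn-1-yl}lithium | [Li]C#CCOCc1ccc(OC)cc1 | intermediate
11 | rac-6-[(4-methoxyphenyl)methoxy]hex-1-en-4-yn-3-ol | C=CC(O)C#CCOCc1ccc(OC)cc1 | intermediate
12 | rac-(4E)-6-[(4-methoxyphenyl)methoxy]hexa-1,4-dien-3-ol | C=CC(O)/C=C/COCc1ccc(OC)cc1 | intermediate
13 | (1R)-1-[(2R,3R)-3-{[(4-methoxyphenyl)methoxy]methyl}oxiran-2-yl]prop-2-en-1-ol | C=C[C@@H](O)[C@H]1O[C@@H]1COCc1ccc(OC)cc1 | intermediate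
14 | [(2-bromoprop-2-en-1-yl)oxy](tert-butyl)dimethylsilane | C=C(Br)CO[Si](C)(C)C(C)(C)C | intermediate
15 | [3-(TBS-oxy)prop-1-en-2-yl]lithium | [Li]C(=C)CO[Si](C)(C)C(C)(C)C | intermediate
16 | [3-(TBS-oxy)prop-1-en-2-yl]magnesium bromide | Br[Mg]C(=C)CO[Si](C)(C)C(C)(C)C | intermediate
17 | (2S,3S,4R)-3-[3-(TBS-oxy)prop-1-en-2-yl]-1-(PMB-oxy)hex-5-ene-2,4-diol | C=C[C@@H](O)[C@H](C(=C)CO[Si](C)(C)C(C)(C)C)[C@H](O)COCc1ccc(OC)cc1 | intermediate
18 | (2S,3S,4R)-3-[3-(TBS-oxy)prop-1-en-2-yl]hex-5-ene-1,2,4-triol | C=C[C@@H](O)[C@H](C(=C)CO[Si](C)(C)C(C)(C)C)[C@H](O)CO | intermediate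
19 | (2S,3S,4R)-2,4-dihydroxy-3-[3-(TBS-oxy)prop-1-en-2-yl]hex-5-en-1-yl 4-methylbenzenesulfonate | C=C[C@@H](O)[C@H](C(=C)CO[Si](C)(C)C(C)(C)C)[C@H](O)COS(=O)(=O)c1ccc(C)cc1 | intermediate
20 | (3R,4S)-4-[(2S)-oxiran-2-yl]-5-[(TBS-oxy)methyl]hexa-1,5-dien-3-ol | C=C[C@@H](O)[C@H](C(=C)CO[Si](C)(C)C(C)(C)C)[C@H]1CO1 | intermediate
21 | (3R,4R)-3-(TBS-oxy)-4-[(2S)-oxiran-2-yl]-5-[(TBS-oxy)methyl]hexa-1,5-diene | C=C[C@@H](O[Si](C)(C)C(C)(C)C)[C@H](C(=C)CO[Si](C)(C)C(C)(C)C)[C@H]1CO1 | intermediate
22 | 3,3-diethoxyprop-1-yne | C#CC(OCC)OCC | starting material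
23 | [3-methylidene-4-(TBDPS-oxy)butyl]lithium | [Li]CCC(=C)CO[Si](c1ccccc1)(c1ccccc1)C(C)(C)C | intermediate
24 | [3-methylidene-4-(TBDPS-oxy)butyl]copper | [Cu]CCC(=C)CO[Si](c1ccccc1)(c1ccccc1)C(C)(C)C | intermediate
25 | [(2Z)-1,1-diethoxy-6-methylidene-7-(TBDPS-oxy)hept-2-en-2-yl]copper | C=C(CO[Si](c1ccccc1)(c1ccccc1)C(C)(C)C)CC/C=C(\[Cu])C(OCC)OCC | intermediate
26 | (3R,4R,5R,7E)-7-(diethoxymethyl)-3-(TBS-oxy)-4-[3-(TBS-oxy)prop-1-en-2-yl]-11-[(TBDPS-oxy)methyl]dodeca-1,7,11-trien-5-ol | C=C(CO[Si](c1ccccc1)(c1ccccc1)C(C)(C)C)CC/C=C(/C(OCC)OCC)C[C@@H](O)[C@@H](C(=C)CO[Si](C)(C)C(C)(C)C)[C@H](O[Si](C)(C)C(C)(C)C)C=C | intermediate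
27 | (2S)-2-methylbutanoic acid | CC[C@H](C)C(=O)O | starting material
28 | (3R,4R,5R,7E)-7-(diethoxymethyl)-3-(TBS-oxy)-4-[3-(TBS-oxy)prop-1-en-2-yl]-11-[(TBDPS-oxy)methyl]dodeca-1,7,11-trien-5-yl (2S)-2-methylbutanoate | C=C(CO[Si](c1ccccc1)(c1ccccc1)C(C)(C)C)CC/C=C(/C(OCC)OCC)C[C@@H](OC(=O)[C@@H](C)CC)[C@@H](C(=C)CO[Si](C)(C)C(C)(C)C)[C@H](O[Si](C)(C)C(C)(C)C)C=C | intermediate
29 | (3R,4S,5R,7E)-7-formyl-3-hydroxy-4-(3-hydroxyprop-1-en-2-yl)-11-[(TBDPS-oxy)methyl]dodeca-1,7,11-trien-5-yl (2S)-2-methylbutanoate | C=C(CO[Si](c1ccccc1)(c1ccccc1)C(C)(C)C)CC/C=C(/C=O)C[C@@H](OC(=O)[C@@H](C)CC)[C@@H](C(=C)CO)[C@H](O)C=C | intermediate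
30 | 29 with C12 oxidised to the aldehyde (C6 hydroxyl still free) | C=C(CO[Si](c1ccccc1)(c1ccccc1)C(C)(C)C)CC/C=C(/C=O)C[C@@H](OC(=O)[C@@H](C)CC)[C@@H](C(=C)C=O)[C@H](O)C=C | intermediate
31 | lactol of 30 between O6 and C12 (both C12 epimers) | C=C1C(O)O[C@H](C=C)[C@H]1[C@H](OC(=O)[C@@H](C)CC)C/C(C=O)=C\CCC(=C)CO[Si](c1ccccc1)(c1ccccc1)C(C)(C)C | intermediate
32 | (1R,3E)-1-[(2R,3R)-2-ethenyl-4-methylidene-5-oxooxolan-3-yl]-3-formyl-7-[(TBDPS-oxy)methyl]octa-3,7-dien-1-yl (2S)-2-methylbutanoate | C=C1C(=O)O[C@H](C=C)[C@H]1[C@H](OC(=O)[C@@H](C)CC)C/C(C=O)=C\CCC(=C)CO[Si](c1ccccc1)(c1ccccc1)C(C)(C)C | intermediate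
33 | 15-O-TBDPS ether of the target | C=C1C(=O)O[C@@H]2/C=C(/CO[Si](c3ccccc3)(c3ccccc3)C(C)(C)C)CC/C=C(/C=O)C[C@@H](OC(=O)[C@@H](C)CC)[C@@H]12 | intermediate
34 | (6R,7R,8R)-15-hydroxy-8-[(2S)-2-methylbutanoyloxy]-14-oxogermacra-1(10),4,11(13)-trien-12,6-olide, both ring olefins cis in the ring (CNP0168859.6) | C=C1C(=O)O[C@@H]2/C=C(/CO)CC/C=C(/C=O)C[C@@H](OC(=O)[C@@H](C)CC)[C@@H]12 | target

## Step count and least certain steps

Total step count: 18. Longest linear sequence: 14 steps (steps 4–7 and 9–18, from 7 to 34).

Step 13 (key step, proposed new method). The alkenylcopper 25 may lose ethoxide by β-elimination before it meets the epoxide, the more so once BF3 is present. The alkylcopper may also deprotonate the terminal alkyne instead of adding to it, and BF3 may rearrange the epoxide if the opening is slow. Fallback with known chemistry, in two separate operations: 6 and 22 are taken to 25 as in step 13, and 25 is quenched with iodine to the vinyl iodide tert-butyl{[(5Z)-7,7-diethoxy-6-iodo-2-methylidenehept-5-en-1-yl]oxy}diphenylsilane F1, a known outcome for alkenylcopper reagents from propargylic acetals. Iodine–lithium exchange (t-BuLi, Et2O, −78 °C) gives the corresponding alkenyllithium F2 with retention. F2 opens 21 at C9 in the presence of BF3·OEt2 at −78 °C, the established alkenyllithium/BF3 opening of terminal epoxides. The fallback sets out from 6 and 22 and returns at 26.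

Step 17. Ring closure may lose out to oligomerisation, the new trisubstituted olefin may form ring-trans, or ruthenium hydride species may move the olefins at 80 °C. Fallback, ring closure before the lactone exists: 28 is cyclised by the same metathesis to the silylated ten-membered acetal F3, a substrate free of the lactone constraint; it does carry an unconjugated C1=C10 bond, so six-membered closure onto C10 must be watched there. Aqueous acid as in step 15 gives the cyclic diol enal F4, and TEMPO/PhI(OAc)2 as in step 16 closes the lactone on the ring. The fallback sets out from 28 and returns at 33.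

Step 9. The alkenyl group may be delivered to C8 instead of C7, since C7 is the more hindered carbon, and magnesium bromide may open the epoxide to a bromohydrin. Fallback on a five-membered template where regiochemistry cannot arise:
- Commercial (5S)-5-(hydroxymethyl)furan-2(5H)-one F5 is converted to its PMB ether F6 (PMB trichloroacetimidate, cat. camphorsulfonic acid).
- Copper-mediated conjugate addition of 16 (made from 14 through 15 as in step 9; CuBr·SMe2, TMSCl, THF, −78 °C) anti to the C8 substituent gives, through the silyl ketene acetal F7, the trans lactone (4R,5S)-4-[3-(TBS-oxy)prop-1-en-2-yl]-5-(PMB-oxymethyl)oxolan-2-one F8.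
- Enolate hydroxylation (KN(SiMe3)2, then 2-(benzenesulfonyl)-3-phenyloxaziridine, −78 °C) anti to the new C7 substituent gives the (3S,4S,5S)-3-hydroxy lactone F9.
- Reduction with i-Bu2AlH gives the lactol F10, and Wittig methylenation (Ph3P=CH2) opens it to 17.

Both stereochemical events are ring-controlled and of a well-established kind, and the sequence has the same length as steps 4–7 and 9. The fallback sets out from 14 and returns at 17.

Step 15. Cleavage of the hindered C6 silyl ether may lag behind, and forcing it may start to remove the TBDPS group or move the acyl group from O8 to O6. Fallback in two stages: HF·pyridine in THF/pyridine removes only the two TBS groups of 28 and gives the diol acetal F11. TEMPO/PhI(OAc)2 then gives the lactone acetal F12, so that O6 is tied up before any acid is used. Brief treatment with wet acid (pyridinium p-toluenesulfonate, acetone/water) frees the enal. The fallback sets out from 28 and returns at 32.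

## Further compounds

F1 | step 13 | tert-butyl{[(5Z)-7,7-diethoxy-6-iodo-2-methylidenehept-5-en-1-yl]oxy}diphenylsilane | C=C(CO[Si](c1ccccc1)(c1ccccc1)C(C)(C)C)CC/C=C(\I)C(OCC)OCC
F2 | step 13 | alkenyllithium from F1 (lithium in place of iodine, geometry retained) | C=C(CO[Si](c1ccccc1)(c1ccccc1)C(C)(C)C)CC/C=C(\[Li])C(OCC)OCC
F3 | step 17 | ring-closed 28: ten-membered ring with 6-OTBS, 12-OTBS, 15-OTBDPS, C14 diethyl acetal and the 8-ester | C=C(CO[Si](C)(C)C(C)(C)C)[C@H]1[C@H](O[Si](C)(C)C(C)(C)C)/C=C(/CO[Si](c2ccccc2)(c2ccccc2)C(C)(C)C)CC/C=C(/C(OCC)OCC)C[C@H]1OC(=O)[C@@H](C)CC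
F4 | step 17 | cyclic 6,12-diol 14-enal with 15-OTBDPS and the 8-ester | C=C(CO)[C@H]1[C@H](O)/C=C(/CO[Si](c2ccccc2)(c2ccccc2)C(C)(C)C)CC/C=C(/C=O)C[C@H]1OC(=O)[C@@H](C)CC
F5 | step 9 | (5S)-5-(hydroxymethyl)furan-2(5H)-one | O=C1C=C[C@@H](CO)O1
F6 | step 9 | (5S)-5-{[(4-methoxyphenyl)methoxy]methyl}furan-2(5H)-one | O=C1C=C[C@@H](COCc2ccc(OC)cc2)O1
F7 | step 9 | trimethylsilyl ketene acetal of F8 | C[Si](C)(C)OC1=C[C@H](C(=C)CO[Si](C)(C)C(C)(C)C)[C@@H](COCc2ccc(OC)cc2)O1
F8 | step 9 | (4R,5S)-4-[3-(TBS-oxy)prop-1-en-2-yl]-5-(PMB-oxymethyl)oxolan-2-one | O=C1C[C@H](C(=C)CO[Si](C)(C)C(C)(C)C)[C@@H](COCc2ccc(OC)cc2)O1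
F9 | step 9 | (3S,4S,5S)-3-hydroxy-4-[3-(TBS-oxy)prop-1-en-2-yl]-5-(PMB-oxymethyl)oxolan-2-one | O=C1[C@@H](O)[C@H](C(=C)CO[Si](C)(C)C(C)(C)C)[C@@H](COCc2ccc(OC)cc2)O1
F10 | step 9 | lactol of F9 (both anomers) | OC1[C@@H](O)[C@H](C(=C)CO[Si](C)(C)C(C)(C)C)[C@@H](COCc2ccc(OC)cc2)O1
F11 | step 15 | 6,12-diol of 28 with the C14 diethyl acetal kept | C=C(CO[Si](c1ccccc1)(c1ccccc1)C(C)(C)C)CC/C=C(/C(OCC)OCC)C[C@@H](OC(=O)[C@@H](C)CC)[C@@H](C(=C)CO)[C@H](O)C=C
F12 | step 15 | C14 diethyl acetal of 32 | C=C1C(=O)O[C@H](C=C)[C@H]1[C@H](OC(=O)[C@@H](C)CC)C/C(C(OCC)OCC)=C\CCC(=C)CO[Si](c1ccccc1)(c1ccccc1)C(C)(C)C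
A1 | alternative 1 | eleven-membered cyclic sulfone (sulfur between C1 and C10, C14 methyl ester on C10, O6/O12 acetonide, 8-OPMB, 15-OTBDPS) | C=C1COC(C)(C)O[C@@H]2/C=C(/CO[Si](c3ccccc3)(c3ccccc3)C(C)(C)C)CCCS(=O)(=O)C(C(=O)OC)C[C@@H](OCc3ccc(OC)cc3)[C@@H]12
A2 | alternative 1 | methyl cyclodeca-1(10),4-diene-14-oate, both olefins ring-cis, O6/O12 acetonide, 8-OPMB, 15-OTBDPS | C=C1COC(C)(C)O[C@@H]2/C=C(/CO[Si](c3ccccc3)(c3ccccc3)C(C)(C)C)CC/C=C(/C(=O)OC)C[C@@H](OCc3ccc(OC)cc3)[C@@H]12
A3 | alternative 2 | open-chain C8 aldehyde with a 3-(tributylstannylmethyl)butenolide at C6, 14-OTBS, 15-OTBDPS | O=CC/C(CO[Si](C)(C)C(C)(C)C)=C\CC/C(CO[Si](c1ccccc1)(c1ccccc1)C(C)(C)C)=C\[C@@H]1C=C(C[Sn](CCCC)(CCCC)CCCC)C(=O)O1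
A4 | alternative 2 | 8-hydroxy cis,cis-germacranolide with the α-methylene lactone, 14-OTBS, 15-OTBDPS | C=C1C(=O)O[C@@H]2/C=C(/CO[Si](c3ccccc3)(c3ccccc3)C(C)(C)C)CC/C=C(/CO[Si](C)(C)C(C)(C)C)C[C@@H](O)[C@@H]12
A5 | alternative 3 | cis-1,6-dialkenylcyclohex-2-en-1-ol: (E)-2-(PMB-oxy)vinyl on the C6 carbinol, 3-(TBS-oxy)prop-1-en-2-yl on C1, 15-OTBDPS on C4 | O[C@]1(/C=C/OCc2ccc(OC)cc2)C=C(CO[Si](c2ccccc2)(c2ccccc2)C(C)(C)C)CC[C@H]1C(=C)CO[Si](C)(C)C(C)(C)C
A6 | alternative 3 | 8-(PMB-oxy)cyclodeca-1(10),4-dien-6-one, both olefins ring-cis, 14-OTBS, 15-OTBDPS | O=C1/C=C(/CO[Si](c2ccccc2)(c2ccccc2)C(C)(C)C)CC/C=C(/CO[Si](C)(C)C(C)(C)C)C[C@@H](OCc2ccc(OC)cc2)C1
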